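(Readings and results come from a simulation for substances that don't exist; noise was put on by code.)

The product of this coupling comes in a burst and then creeps: Thursday's run reads 50 % at 2.00 min and 76 % at 25.0 min. Two chemists dispute what slow feeding does to the yield.

| flask | electrophile | nucleophile | solid base | protic impurity | remark | time |
|---|---|---|---|---|---|---|
| Thursday's | 16 mM | 16.8 mM | 32 mM | 4.8 mM | run made earlier |  |
| Wednesday's | 16 mM | 11 mM | 32 mM | 4.8 mM | run made earlier |  |
| Sunday's | 16 mM | 25 mM | 32 mM | 4.8 mM | run made earlier |  |
| epsilon | 16 mM (fed, over 30 min) | 16.8 mM | 32.0 mM | 4.80 mM | all else is in the flask from the start; the feed brings no volume worth counting | 40 min |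
| alpha | 16 mM | 16.8 mM | 32.0 mM | 4.80 mM | everything together at the start | 40 min |
| delta | 16 mM (in portions, 3, over 30 min) | 16.8 mM | 32.0 mM | 4.80 mM | first portion at the start, last at 30 min | 40 min |
| theta | 16 mM | 16.8 mM (fed, over 30 min) | 32.0 mM | 4.80 mM | all else is in the flask from the start; the feed brings no volume worth counting | 40 min |

| run | time / min | product / % | electrophile / % |
|---|---|---|---|
| Thursday's | 2.00 | 50 | 47 |
| Thursday's | 6.00 | 62 | 31 |
| Thursday's | 12.0 | 67 | 21 |
| Thursday's | 15.0 | 70 | 20 |
| Thursday's | 25.0 | 76 | 13 |
| Wednesday's | 2.00 | 36 | 61 |
| Wednesday's | 4.00 | 44 | 53 |
| Wednesday's | 6.00 | 46 | 49 |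
| Wednesday's | 12.0 | 56 | 40 |
| Wednesday's | 25.0 | 59 | 28 |
| Sunday's | 5.00 | 81 | 14 |
| Sunday's | 10.0 | 89 | 10 |
| Sunday's | 15.0 | 95 | 4 |
| Sunday's | 20.0 | 88 | 3 |
| Sunday's | 25.0 | 91 | 0 |

(readings scatter by 2 percentage points)

- given per volume of solution although it is solid: solid base
- the numbers in the tables scatter with a standard deviation of 2 percentage points
- at the start none of the solid base is in solution

- the flask that comes out highest in amount of product, in percent of the electrophile charged, or "all alike" when all lie within 1.5 percentage points (epsilon / alpha / delta / theta / all alike)
- product at the end, in percent of the electrophile charged, epsilon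
- product at the end, in percent of the electrophile charged, alpha
- product at the end, in percent of the electrophile charged, delta
- product at the end, in percent of the electrophile charged, theta

The first chemist reasons from the product made. Carrying Thursday's curve on gives alpha 80 %, and theta, the argument runs, comes out “slightly best”. The forecast is this chemist's: 71 % for epsilon, 73 % for delta, 83 % for theta, with theta highest.

The second chemist works with the fraction left. At 25.0 min, Thursday's product and electrophile leave a gap of 11.0 % of the charge. She reads this gap as electrophile lost one for one to the impurity, so 63.3 % of the impurity remains. Summed over time, the electrophile readings equal 6.86 min at full charge. If the loss goes as electrophile times impurity, the logarithm of the impurity left falls in step with that sum. This gives 34.7 min, a reading with the scatter of its data, for her loss half-life: the time in which electrophile facing impurity held at its charge halves by this pseudo-first-order loss.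

In theta, nucleophile arrives evenly over 30 min, so electrophile waits 15.0 min on average, and 74.1 % survives that wait. The loss this implies is less than the impurity charge permits, 30.0 % of the electrophile. So her own figure for theta lies below the forecast's.

The simulation gives 77.9 % for epsilon, 79.8 % for alpha, 76.7 % for delta and 72.7 % for theta, so alpha is highest. The first chemist's view holds for alpha, charged as Thursday's run was, where 80 % stands beside 79.8 %.

    solid base ⇌ free base, rate k1*(cs1 - [free base]) while solid is left; crystals form when [free base] > cs1 (solubility = 6.30 mM, k = 3.75 × 10⁻⁴ /s)
    electrophile + nucleophile → acid set free + product (k = 1.15 /M/s)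
    electrophile + protic impurity → quenched substrate (k = 0.0676 /M/s)
    nucleophile + acid set free ⇌ protonated nucleophile, settled at all times (K = 2690 /M)
    acid set free + free base ⇌ salt of the base, settled at all times (K = 48000 /M)

Against the loss half-life of 34.7 min, alpha's coupling half-life at charged amounts is far shorter, at 0.60 min, and by 40.0 min it has reached 26 min, when alpha holds 12.4 % quenched substrate, in percent of the electrophile charged. In theta, the mean nucleophile of 0.727 mM over the first 30 min gives a coupling half-life of 13.8 min, shorter than the 35.6 min that the constants give for the loss with impurity at its charge by a factor of just 2.58, and at 40.0 min theta holds 20.0 % quenched substrate.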